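The 1,2-dioxane ring O1–O2–C3–C4–C5–C6 is formed in one operation by adding singlet oxygen across C3 and C6 of a cyclic diene. A temporary C3–C9 bond turns the atoms C3 to C9 into a seven-membered carbocycle, so that the C8 methyl stereocentre lies in the ring, separated from C6 only by C7. The cycloaddition then creates both C–O bonds and fixes quaternary C6 relative to C8 by choice of π-face. The precursor is (S)-3,5,7-trimethylcyclohepta-2,4-dien-1-one (diene C3=C4–C5=C6, ketone C9), made by ring-closing metathesis from a commercial enantiopure bromo ester. Baeyer–Villiger cleavage of C3–C9, peroxycarbenium addition of C2 and chain extension at C9 complete the target.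

Key step: step 7

Atom labels (target numbering, used throughout): O1–O2–C3(–C2H2–C1O2H)–C4(Me)–C5H2–C6(Me)–C7H2–C8H(Me)–C9H2–(CH2)8–Ph.
Assumption: methyl (R)-3-bromo-2-methylpropanoate is bought as the single enantiomer; its stereocentre becomes C8.

**Route**

Step 1
Reactants: 1 methyl (R)-3-bromo-2-methylpropanoate; 2 2-bromopropene
Product: 4 methyl (S)-2,4-dimethylpent-4-enoate, via alkylzinc bromide 3 (not isolated)
Conditions: Zn dust, LiCl, THF, 40 °C; then 2, PdCl2(dppf) (3 mol%), THF, 50 °C
Reagents that add atoms: none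
Why: Zinc insertion into the primary C–Br bond gives a β-zincio ester whose stereocentre is not the metal-bearing carbon and therefore keeps its configuration, and Negishi coupling with the vinyl bromide under palladium catalysis joins C7 to C6.

Step 2
Reactants: 4 methyl (S)-2,4-dimethylpent-4-enoate
Product: 5 (2S)-N-methoxy-N,2,4-trimethylpent-4-enamide
Conditions: MeNH(OMe)·HCl, i-PrMgCl, THF, −20 °C
Reagents that add atoms: N,O-dimethylhydroxylamine hydrochloride, CNOC.Cl
Why: Weinreb amide formation by attack of the chloromagnesium amide on the ester is fast at −20 °C, a temperature at which the α-stereocentre C8 is not enolised.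

Step 3
Reactants: 5 (2S)-N-methoxy-N,2,4-trimethylpent-4-enamide; 6 prop-1-ynylmagnesium bromide
Product: 7 (5S)-5,7-dimethyloct-7-en-2-yn-4-one
Conditions: 6 (1.3 equiv), THF, 0 °C; inverse quench into cold aqueous NaHSO4
Reagents that add atoms: none
Why: Weinreb ketone synthesis, in which the magnesium-chelated tetrahedral adduct survives until the quench and so prevents a second addition, while the acidic inverse quench protonates the liberated amine before it can add to the ynone.

Step 4
Reactants: 7 (5S)-5,7-dimethyloct-7-en-2-yn-4-one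
Product: 8 (2Z,5S)-2-iodo-5,7-dimethylocta-2,7-dien-4-one
Conditions: NaI, AcOH, 23 °C, dark
Reagents that add atoms: sodium iodide, [Na+].[I-]
Why: Conjugate hydroiodination of the ynone, with iodide adding to the β-carbon and hydrogen delivered trans to it, gives the kinetic (Z)-β-iodoenone with iodine cis to the carbonyl, the geometry that C3=C4 must have in the ring.

Step 5
Reactants: 8 (2Z,5S)-2-iodo-5,7-dimethylocta-2,7-dien-4-one; 9 tributyl(vinyl)stannane
Product: 10 (3Z,6S)-3,6,8-trimethylnona-1,3,8-trien-5-one
Conditions: 9, PdCl2(MeCN)2 (5 mol%), DMF, 23 °C, dark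
Reagents that add atoms: none
Why: Stille coupling under neutral conditions at room temperature replaces iodine by vinyl with retention of the alkene geometry and does not enolise C8.

Step 6
Reactants: 10 (3Z,6S)-3,6,8-trimethylnona-1,3,8-trien-5-one
Product: 11 (S)-3,5,7-trimethylcyclohepta-2,4-dien-1-one
Conditions: second-generation Hoveyda–Grubbs catalyst (5 mol%), 1,4-benzoquinone (10 mol%), toluene (5 mM), 70 °C
Reagents that add atoms: none
Why: Ring-closing metathesis starts at the monosubstituted vinyl terminus and closes onto the 1,1-disubstituted alkene, the (Z)-C3=C4 bond holding the two ends within reach, so that the trisubstituted C5=C6 bond and the seven-membered ring form with loss of ethene and without touching C8.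

Step 7
Reactants: 11 (S)-3,5,7-trimethylcyclohepta-2,4-dien-1-one
Product: 12 (1R,3S,5R)-3,5,8-trimethyl-6,7-dioxabicyclo[3.2.2]non-8-en-2-one
Conditions: O2 (1 atm), tetraphenylporphyrin (1 mol%), CH2Cl2, −20 °C, white LED
Reagents that add atoms: dioxygen, O=O
Why: Visible-light sensitisation converts O2 into singlet oxygen, which should add in a concerted, suprafacial [4+2] manner across C3 and C6 of the diene that the ring holds s-cis, the reaction type established for tropones and cyclohepta-1,3-dienes. The six-membered peroxide ring O1–O2–C3–C4=C5–C6 is closed by cycloaddition, both C–O bonds forming together across the two diene termini, so no ring-size alternative exists. C3 and C6 arise in the same event and are necessarily bridged cis by O1–O2, on the face away from the C7–C8–C9 bridge; only the π-face remains to be chosen. C8 makes that choice: in the preferred ring conformer its methyl is pseudo-equatorial and the C7–C8 fold covers one face, so oxygen should enter anti to the fold, which leaves the methyl on the peroxide side of the bicycle and gives the C6/C8 relationship of the target. The step therefore needs facial diastereoselectivity, secured only by this conformational bias and expected to be useful but incomplete (the minor adduct should be separable by chromatography), and chemoselectivity for cycloaddition over ene hydroperoxidation at the allylic methyl and methylene groups, secured by the cisoid geometry of the ring diene. Neutral conditions at low temperature should keep the ketone α-centre C8 from epimerising.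

Step 8
Reactants: 12 (1R,3S,5R)-3,5,8-trimethyl-6,7-dioxabicyclo[3.2.2]non-8-en-2-one
Product: 13 (1R,3S,5S,8S)-3,5,8-trimethyl-6,7-dioxabicyclo[3.2.2]nonan-2-one
Conditions: KO2C–N=N–CO2K (excess), AcOH, CH2Cl2, 0 → 23 °C
Reagents that add atoms: none
Why: Diimide reduction, a concerted syn transfer of two hydrogens that spares the O–O bond and the ketone, should take place on the face of C4=C5 next to the unsubstituted two-atom peroxide bridge and not on the face under the three-carbon bridge, which places the C4 methyl on the side of C9 and so sets C4.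

Step 9
Reactants: 13 (1R,3S,5S,8S)-3,5,8-trimethyl-6,7-dioxabicyclo[3.2.2]nonan-2-one
Product: 14 (1R,4S,6S,9S)-4,6,9-trimethyl-2,7,8-trioxabicyclo[4.2.2]decan-3-one
Conditions: mCPBA, NaHCO3, CH2Cl2, 0 → 23 °C
Reagents that add atoms: 3-chloroperoxybenzoic acid (mCPBA), OOC(=O)c1cccc(Cl)c1
Why: Baeyer–Villiger oxidation in which the peroxy-substituted bridgehead C3, helped by the lone pair of O2 as an α-alkoxy carbon is, should migrate in preference to the secondary alkyl carbon C8 and with retention, so that oxygen is inserted between C9 and C3 and C3 becomes an acylal.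

Step 10
Reactants: 14 (1R,4S,6S,9S)-4,6,9-trimethyl-2,7,8-trioxabicyclo[4.2.2]decan-3-one; 15 tert-butyl[(1-methoxyethenyl)oxy]dimethylsilane
Product: 17 (2S)-3-[(3S,5S,6S)-6-(2-methoxy-2-oxoethyl)-3,5-dimethyl-1,2-dioxan-3-yl]-2-methylpropanoic acid, via trimethylsilyl ester 16 (not isolated)
Conditions: 15 (2.5 equiv), TMSOTf (1.1 equiv), CH2Cl2, −78 °C; then aqueous pH 4 buffer
Reagents that add atoms: none
Why: The silyl triflate opens the acylal to a silyl carboxylate and a cyclic peroxycarbenium ion, to which the ketene silyl acetal adds in a Mukaiyama-type reaction along the axial trajectory of the half-chair that keeps the C4 methyl and the C6 side chain pseudo-equatorial, that is trans to the axial C6 methyl, which puts C2 cis to the C4 methyl and sets C3.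

Step 11
Reactants: 17 (2S)-3-[(3S,5S,6S)-6-(2-methoxy-2-oxoethyl)-3,5-dimethyl-1,2-dioxan-3-yl]-2-methylpropanoic acid
Product: 18 methyl 2-[(3S,4S,6R)-6-[(2S)-3-hydroxy-2-methylpropyl]-4,6-dimethyl-1,2-dioxan-3-yl]acetate
Conditions: BH3·THF, THF, 0 °C; then MeOH
Reagents that add atoms: none
Why: Chemoselective borane reduction, which proceeds through the acyloxyborane of the free acid much faster than reduction of the methyl ester and leaves the dialkyl peroxide and C8 untouched.

Step 12
Reactants: 18 methyl 2-[(3S,4S,6R)-6-[(2S)-3-hydroxy-2-methylpropyl]-4,6-dimethyl-1,2-dioxan-3-yl]acetate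
Product: 19 methyl 2-[(3S,4S,6S)-4,6-dimethyl-6-[(2S)-2-methyl-3-oxopropyl]-1,2-dioxan-3-yl]acetate
Conditions: Dess–Martin periodinane, NaHCO3, CH2Cl2, 0 → 23 °C
Reagents that add atoms: none
Why: Dess–Martin oxidation under buffered, non-basic conditions stops at the aldehyde and should neither epimerise the α-stereocentre C8 nor affect the peroxide.

Step 13
Reactants: 20 (8-bromooctyl)benzene
Product: 21 triphenyl(8-phenyloctyl)phosphonium bromide
Conditions: PPh3, MeCN, reflux
Reagents that add atoms: triphenylphosphine, c1ccc(cc1)P(c1ccccc1)c1ccccc1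
Why: SN2 quaternisation of triphenylphosphine by the primary alkyl bromide.

Step 14
Reactants: 19 methyl 2-[(3S,4S,6S)-4,6-dimethyl-6-[(2S)-2-methyl-3-oxopropyl]-1,2-dioxan-3-yl]acetate; 21 triphenyl(8-phenyloctyl)phosphonium bromide
Product: 23 methyl 2-[(3S,4S,6R)-4,6-dimethyl-6-[(2S,3Z)-2-methyl-11-phenylundec-3-en-1-yl]-1,2-dioxan-3-yl]acetate, via phosphonium ylide 22 (not isolated)
Conditions: 21 (1.3 equiv), NaN(SiMe3)2 (1.2 equiv), THF, 0 °C; then 19, −78 → −20 °C
Reagents that add atoms: none
Why: Wittig olefination with a preformed non-stabilised ylide is fast at −78 °C, so that the aldehyde should be consumed before C8 can epimerise or the β-peroxy ester can eliminate, and the geometry of the new C9=C10 bond, expected to be Z, is of no consequence.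

Step 15
Reactants: 23 methyl 2-[(3S,4S,6R)-4,6-dimethyl-6-[(2S,3Z)-2-methyl-11-phenylundec-3-en-1-yl]-1,2-dioxan-3-yl]acetate
Product: 24 methyl 2-[(3S,4S,6R)-4,6-dimethyl-6-[(2R)-2-methyl-11-phenylundecyl]-1,2-dioxan-3-yl]acetate
Conditions: KO2C–N=N–CO2K, AcOH, MeOH/CH2Cl2, 0 → 23 °C
Reagents that add atoms: none
Why: Diimide reduction saturates the unhindered disubstituted alkene by concerted syn hydrogen transfer and leaves the peroxide, the ester and the arene unchanged, which catalytic hydrogenation would not.

Step 16
Reactants: 24 methyl 2-[(3S,4S,6R)-4,6-dimethyl-6-[(2R)-2-methyl-11-phenylundecyl]-1,2-dioxan-3-yl]acetate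
Product: 25 2-[(3S,4S,6R)-4,6-dimethyl-6-[(2R)-2-methyl-11-phenylundecyl]-1,2-dioxan-3-yl]acetic acid
Conditions: LiOH, THF/H2O, 0 → 23 °C; then 1 M HCl to pH 3
Reagents that add atoms: lithium hydroxide, [Li+].[OH-]
Why: Saponification of the unhindered methyl ester with hydroxide at 0 °C, followed by mild acidification, under which 1,2-dioxane-3-acetates are expected to be hydrolysed faster than base opens the ring.

**Compound list**

1 | methyl (R)-3-bromo-2-methylpropanoate | COC(=O)[C@@H](C)CBr | starting material
2 | 2-bromopropene | CC(Br)=C | starting material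
3 | [(2R)-3-methoxy-2-methyl-3-oxopropyl]zinc bromide | COC(=O)[C@@H](C)C[Zn]Br | intermediate
4 | methyl (S)-2,4-dimethylpent-4-enoate | COC(=O)[C@@H](C)CC(C)=C | intermediate
5 | (2S)-N-methoxy-N,2,4-trimethylpent-4-enamide | CON(C)C(=O)[C@@H](C)CC(C)=C | intermediate
6 | prop-1-ynylmagnesium bromide | CC#C[Mg]Br | starting material
7 | (5S)-5,7-dimethyloct-7-en-2-yn-4-one | CC#CC(=O)[C@@H](C)CC(C)=C | intermediate
8 | (2Z,5S)-2-iodo-5,7-dimethylocta-2,7-dien-4-one | C/C(I)=C/C(=O)[C@@H](C)CC(C)=C | intermediate
9 | tributyl(vinyl)stannane | C=C[Sn](CCCC)(CCCC)CCCC | starting material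
10 | (3Z,6S)-3,6,8-trimethylnona-1,3,8-trien-5-one | C=C/C(C)=C\C(=O)[C@@H](C)CC(C)=C | intermediate
11 | (S)-3,5,7-trimethylcyclohepta-2,4-dien-1-one | C[C@@H]1C(=O)C=C(C)C=C(C)C1 | intermediate
12 | (1R,3S,5R)-3,5,8-trimethyl-6,7-dioxabicyclo[3.2.2]non-8-en-2-one | C[C@@H]1C(=O)[C@@H]2OO[C@](C)(C1)C=C2C | intermediate
13 | (1R,3S,5S,8S)-3,5,8-trimethyl-6,7-dioxabicyclo[3.2.2]nonan-2-one | C[C@@H]1C(=O)[C@@H]2OO[C@](C)(C1)C[C@@H]2C | intermediate
14 | (1R,4S,6S,9S)-4,6,9-trimethyl-2,7,8-trioxabicyclo[4.2.2]decan-3-one | C[C@@H]1C(=O)O[C@@H]2OO[C@](C)(C1)C[C@@H]2C | intermediate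
15 | tert-butyl[(1-methoxyethenyl)oxy]dimethylsilane | COC(=C)O[Si](C)(C)C(C)(C)C | starting material
16 | trimethylsilyl (2S)-3-[(3S,5S,6S)-6-(2-methoxy-2-oxoethyl)-3,5-dimethyl-1,2-dioxan-3-yl]-2-methylpropanoate | C[C@H](C(=O)O[Si](C)(C)C)C[C@]1(C)C[C@H](C)[C@H](CC(=O)OC)OO1 | intermediate
17 | (2S)-3-[(3S,5S,6S)-6-(2-methoxy-2-oxoethyl)-3,5-dimethyl-1,2-dioxan-3-yl]-2-methylpropanoic acid | C[C@H](C(=O)O)C[C@]1(C)C[C@H](C)[C@H](CC(=O)OC)OO1 | intermediate
18 | methyl 2-[(3S,4S,6R)-6-[(2S)-3-hydroxy-2-methylpropyl]-4,6-dimethyl-1,2-dioxan-3-yl]acetate | C[C@H](CO)C[C@]1(C)C[C@H](C)[C@H](CC(=O)OC)OO1 | intermediate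
19 | methyl 2-[(3S,4S,6S)-4,6-dimethyl-6-[(2S)-2-methyl-3-oxopropyl]-1,2-dioxan-3-yl]acetate | C[C@H](C=O)C[C@]1(C)C[C@H](C)[C@H](CC(=O)OC)OO1 | intermediate
20 | (8-bromooctyl)benzene | BrCCCCCCCCc1ccccc1 | starting material
21 | triphenyl(8-phenyloctyl)phosphonium bromide | [Br-].c1ccc(cc1)CCCCCCCC[P+](c1ccccc1)(c1ccccc1)c1ccccc1 | intermediate
22 | triphenyl(8-phenyloctylidene)-λ5-phosphane | c1ccc(cc1)CCCCCCCC=P(c1ccccc1)(c1ccccc1)c1ccccc1 | intermediate
23 | methyl 2-[(3S,4S,6R)-4,6-dimethyl-6-[(2S,3Z)-2-methyl-11-phenylundec-3-en-1-yl]-1,2-dioxan-3-yl]acetate | C[C@H](/C=C\CCCCCCCc1ccccc1)C[C@]1(C)C[C@H](C)[C@H](CC(=O)OC)OO1 | intermediate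
24 | methyl 2-[(3S,4S,6R)-4,6-dimethyl-6-[(2R)-2-methyl-11-phenylundecyl]-1,2-dioxan-3-yl]acetate | C[C@H](CCCCCCCCCc1ccccc1)C[C@]1(C)C[C@H](C)[C@H](CC(=O)OC)OO1 | intermediate
25 | 2-[(3S,4S,6R)-4,6-dimethyl-6-[(2R)-2-methyl-11-phenylundecyl]-1,2-dioxan-3-yl]acetic acid | C[C@H](CCCCCCCCCc1ccccc1)C[C@]1(C)C[C@H](C)[C@H](CC(=O)O)OO1 | target

**Step count**

Total step count: 16. Longest linear sequence: 15 steps (steps 1–12 and 14–16; step 13 is the side branch).

**Steps most likely to fail**

1. Step 7. The two π-faces of the diene may not be told apart well enough. The cycloaddition to a carbonyl-conjugated diene is also slow, so ene hydroperoxidation and the C6-epimeric adduct could consume material.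

   The fallback sets out from 11 and comes back at 12. Ketone 11 is reduced in the 1,2-sense (NaBH4, CeCl3·7H2O, MeOH, −40 °C). The trans alcohol (1R,7S)-3,5,7-trimethylcyclohepta-2,4-dien-1-ol F1 is separated from its C9 epimer, which is re-oxidised to 11 with MnO2 and recycled. Silylation (tert-butyldimethylsilyl chloride, imidazole, DMF) gives silyl ether F2. Its diene is no longer conjugated to a carbonyl and should react faster with singlet oxygen. The trans siloxy and methyl groups can both be pseudo-equatorial in one ring conformer only, which fixes the fold of the ring, and the siloxy group on C9 screens the same face as the fold. Photooxygenation under the conditions of step 7 should then give siloxy endoperoxide F3. HF·pyridine in THF releases alcohol F4, and Dess–Martin oxidation gives 12.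

2. Step 9. In the Criegee intermediate the secondary alkyl carbon C8 may migrate in competition with the peroxy-substituted C3, which would lead to the regioisomeric lactone.

   The fallback sets out from 12 and comes back at 14. The oxygen insertion is moved to the unsaturated ketone 12, where C3 is allylic as well as peroxy-substituted and therefore a better migrating group. The oxidant is bis(trimethylsilyl) peroxide with catalytic TMSOTf in CH2Cl2 at −40 °C, a Baeyer–Villiger reagent that does not epoxidise alkenes. This should give unsaturated lactone F5. Diimide reduction as in step 8, again from the peroxide side, then gives 14.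

3. Step 6. The ring closure may stall, because the ruthenium alkylidene formed at the vinyl terminus is conjugated with the ketone and can chelate to it, and closure onto a 1,1-disubstituted alkene is slow. Oligomerisation or Z-to-E isomerisation of C3=C4 could then take over.

   The fallback sets out from 10 and comes back at 11. The carbonyl is taken out of conjugation first: Luche reduction (NaBH4, CeCl3·7H2O, MeOH) of 10 gives trienol F6 as a mixture of carbinol epimers. Ring-closing metathesis of this allylic alcohol with second-generation Grubbs catalyst gives cycloheptadienol F7. Oxidation with Dess–Martin periodinane and NaHCO3 returns to 11.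

Further compounds
F1 | step 7 | (1R,7S)-3,5,7-trimethylcyclohepta-2,4-dien-1-ol | C[C@@H]1[C@@H](O)C=C(C)C=C(C)C1
F2 | step 7 | tert-butyldimethyl{[(1R,7S)-3,5,7-trimethylcyclohepta-2,4-dien-1-yl]oxy}silane | C[C@@H]1[C@@H](O[Si](C)(C)C(C)(C)C)C=C(C)C=C(C)C1
F3 | step 7 | tert-butyldimethyl{[(1R,2R,3S,5R)-3,5,8-trimethyl-6,7-dioxabicyclo[3.2.2]non-8-en-2-yl]oxy}silane | C[C@@H]1[C@@H](O[Si](C)(C)C(C)(C)C)[C@@H]2OO[C@](C)(C1)C=C2C
F4 | step 7 | (1R,2R,3S,5R)-3,5,8-trimethyl-6,7-dioxabicyclo[3.2.2]non-8-en-2-ol | C[C@@H]1[C@@H](O)[C@@H]2OO[C@](C)(C1)C=C2C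
F5 | step 9 | (1R,4S,6R)-4,6,9-trimethyl-2,7,8-trioxabicyclo[4.2.2]dec-9-en-3-one | C[C@@H]1C(=O)O[C@@H]2OO[C@](C)(C1)C=C2C
F6 | step 6 | (3Z,6S)-3,6,8-trimethylnona-1,3,8-trien-5-ol (both C5 epimers) | C=C/C(C)=C\C(O)[C@@H](C)CC(C)=C
F7 | step 6 | (7S)-3,5,7-trimethylcyclohepta-2,4-dien-1-ol (both C1 epimers) | C[C@@H]1C(O)C=C(C)C=C(C)C1
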